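**Plan**

- Retrosynthesis: C10–C11 and C9–CH3 (C19) are cut together, giving the end-group enyne 9 (C1–C10) and the C26 polyenyl iodide 15 (C11–C1'). Enyne 9 is cut further at C8–C9, C7=C8 and the ring bond C5–C6; iodide 15 at C11=C12 and C11'=C12'.
- Enabling feature: the E-trisubstituted C9=C10 alkene carries CH3 on C9 and H on C10, so it is the syn-methylmetalation product of a terminal C9≡C10 alkyne. It sits next to the cyclopentane ring (C2–C6), whose allylic C6–H and tertiary C1 and C5 carbinols tolerate only neutral, acid-free conditions.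
- Forward, end group: the cyclopentane ring (C2–C6) closes in step 2 by aldol condensation of the ozonolysis product of (R)-α-terpineol; epoxidation, reductive opening, Takai olefination, Sonogashira coupling and desilylation give 9 (steps 3–7).
- Forward, chain: pseudoionone is converted to the C15 phosphonium salt, which undergoes Wittig reaction with the C10 dialdehyde and Takai olefination to give 15 (steps 8–11). The two halves are joined last (step 12).
- Stereochemistry: C2 comes from (R)-α-terpineol; C5 from epoxidation anti to the C2 hydroxyisopropyl arm; C6 from protonation of an enol on the face of the C5 hydroxyl. The E alkenes come from Takai olefination, Wittig reaction with thermal equilibration, syn carbometalation and stereoretentive couplings.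

Key step: step 12

Assumption: pseudoionone is used as its pure (3E,5E) isomer and (R)-α-terpineol in enantiopure form; carotenoid numbering (C1–C20, C1'–C20') is used for all fragments.

**Route**

Step 1
Reactants: 1 (R)-(+)-α-terpineol
Product: 2 (3R)-3-(2-hydroxypropan-2-yl)-6-oxoheptanal
Conditions: O3, CH2Cl2/MeOH, −78 °C; then Me2S, −78 °C to rt
Reagents that add atoms: ozone, [O-][O+]=O
Why: Ozonolysis with reductive work-up cleaves the trisubstituted ring alkene into the future C5 methyl ketone and C7 aldehyde without touching the stereocentre or the tertiary carbinol; the product may rest partly as its lactol.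

Step 2
Reactants: 2 (3R)-3-(2-hydroxypropan-2-yl)-6-oxoheptanal
Product: 3 (5R)-5-(2-hydroxypropan-2-yl)-2-methylcyclopent-1-ene-1-carbaldehyde
Conditions: piperidine (cat.), AcOH (cat.), toluene, 70 °C, water removal
Reagents that add atoms: none
Why: Amine/acid-catalysed intramolecular aldol condensation through the aldehyde enamine (C6 attacks the C5 ketone, then dehydration) should close the cyclopentane ring C2–C6 as the formylcyclopentene and not the acetylcyclopentene that hydroxide would favour; C2 is not enolisable and keeps its configuration.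

Step 3
Reactants: 3 (5R)-5-(2-hydroxypropan-2-yl)-2-methylcyclopent-1-ene-1-carbaldehyde
Product: 4 (1S,2S,5R)-2-(2-hydroxypropan-2-yl)-5-methyl-6-oxabicyclo[3.1.0]hexane-1-carbaldehyde (epoxide oxygen trans to the hydroxyisopropyl group)
Conditions: 30% aq. H2O2, NaOH (cat.), MeOH, 0 °C
Reagents that add atoms: hydrogen peroxide, OO
Why: In this Weitz–Scheffer nucleophilic epoxidation the hydroperoxide adds reversibly to C5 and the enolate closes at C6 on the face away from the bulky hydroxyisopropyl group on the neighbouring C2, which should set C5 and C6 with the oxygen anti to the arm.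

Step 4
Reactants: 4 (1S,2S,5R)-2-(2-hydroxypropan-2-yl)-5-methyl-6-oxabicyclo[3.1.0]hexane-1-carbaldehyde
Product: 5 (1R,2R,5R)-2-hydroxy-5-(2-hydroxypropan-2-yl)-2-methylcyclopentane-1-carbaldehyde (formyl group cis to the hydroxyisopropyl group and to the ring methyl, trans to the ring hydroxyl)
Conditions: Na[PhSeB(OEt)3] (from (PhSe)2 and NaBH4 in EtOH), AcOH, EtOH, 0 °C to rt
Reagents that add atoms: none
Why: Organoselenium-mediated reductive opening of an α,β-epoxy carbonyl compound cleaves the C6–O bond to a β-hydroxy enol, which the acetic acid buffer should protonate at C6 on the less hindered face (that of the C5 hydroxyl, away from the C5 methyl and the C2 arm), so hydrogen replaces oxygen with retention; the buffered, hydride-free medium guards against retro-aldol, dehydration and aldehyde reduction.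

Step 5
Reactants: 5 (1R,2R,5R)-2-hydroxy-5-(2-hydroxypropan-2-yl)-2-methylcyclopentane-1-carbaldehyde
Product: 6 (1R,2S,3R)-3-(2-hydroxypropan-2-yl)-2-[(E)-2-iodoethenyl]-1-methylcyclopentan-1-ol
Conditions: CrCl2 (6 equiv), CHI3 (2 equiv), THF, 0 °C to rt, dark
Reagents that add atoms: iodoform, IC(I)I
Why: Takai iodoolefination through the geminal dichromium carbenoid is E-selective and non-basic, so the epimerisable C6 centre and the aldol unit should survive; the aldehyde reacts through its open form, which is in equilibrium with the cis-fused lactol.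

Step 6
Reactants: 6 (1R,2S,3R)-3-(2-hydroxypropan-2-yl)-2-[(E)-2-iodoethenyl]-1-methylcyclopentan-1-ol; 7 trimethylsilylacetylene
Product: 8 (1R,2R,3R)-3-(2-hydroxypropan-2-yl)-1-methyl-2-[(E)-4-(trimethylsilyl)but-1-en-3-yn-1-yl]cyclopentan-1-ol
Conditions: PdCl2(PPh3)2 (3 mol %), CuI (6 mol %), Et3N, THF, rt
Reagents that add atoms: none
Why: Sonogashira coupling of an alkenyl iodide with a terminal alkyne forms C8–C9 with retention of the E geometry and tolerates free tertiary alcohols.

Step 7
Reactants: 8 (1R,2R,3R)-3-(2-hydroxypropan-2-yl)-1-methyl-2-[(E)-4-(trimethylsilyl)but-1-en-3-yn-1-yl]cyclopentan-1-ol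
Product: 9 (1R,2R,3R)-2-[(E)-but-1-en-3-yn-1-yl]-3-(2-hydroxypropan-2-yl)-1-methylcyclopentan-1-ol
Conditions: K2CO3 (cat.), MeOH, rt
Reagents that add atoms: none
Why: Carbonate-catalysed methanolysis of the alkynyl C–Si bond frees the terminal alkyne; with the aldehyde gone the diol is no longer base-sensitive.

Step 8
Reactants: 10 (3E,5E)-pseudoionone
Product: 11 vinyl-ψ-ionol, (4E,6E)-3,7,11-trimethyldodeca-1,4,6,10-tetraen-3-ol (racemic)
Conditions: CH2=CHMgBr, THF, −20 °C to 0 °C; aq. NH4Cl
Reagents that add atoms: vinylmagnesium bromide, C=C[Mg]Br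
Why: 1,2-Grignard addition to the dienone carbonyl gives the tertiary allylic alcohol; its stereocentre is lost in the next step.

Step 9
Reactants: 11 vinyl-ψ-ionol
Product: 12 [(2E,4E,6E)-3,7,11-trimethyldodeca-2,4,6,10-tetraen-1-yl]triphenylphosphonium bromide
Conditions: PPh3·HBr, MeOH, rt; crystallisation (EtOAc)
Reagents that add atoms: triphenylphosphine hydrobromide, Br.c1ccc(cc1)P(c1ccccc1)c1ccccc1
Why: Acid-mediated allylic transposition of the tertiary allylic alcohol with capture by phosphine at the primary terminus gives the conjugated C15 salt; crystallisation should remove the minor 9'Z isomer.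

Step 10
Reactants: 12 C15 phosphonium bromide; 13 (2E,4E,6E)-2,7-dimethylocta-2,4,6-trienedial (3 equiv)
Product: 14 (2E,4E,6E,8E,10E,12E,14E)-2,7,11,15,19-pentamethylicosa-2,4,6,8,10,12,14,18-octaenal (12'-apo-ψ-caroten-12'-al)
Conditions: NaOMe, MeOH/CH2Cl2, 0 °C to rt; then heptane, reflux, dark; crystallisation
Reagents that add atoms: none
Why: Wittig olefination forms C11'=C12'; excess dialdehyde and the lower electrophilicity of the extended product aldehyde should hold the reaction at mono-olefination, and heating equilibrates the new disubstituted alkene to E.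

Step 11
Reactants: 14 C25 aldehyde
Product: 15 (1E,3E,5E,7E,9E,11E,13E,15E)-1-iodo-3,8,12,16,20-pentamethylhenicosa-1,3,5,7,9,11,13,15,19-nonaene
Conditions: CrCl2 (8 equiv), CHI3 (2.5 equiv), THF/1,4-dioxane, 0 °C to rt, dark; used at once
Reagents that add atoms: iodoform, IC(I)I
Why: Takai iodoolefination of a conjugated aldehyde is E-selective and neutral, so it should add C11 as the (E)-alkenyl iodide without disturbing the polyene.

Step 12
Reactants: 9 end-group enyne diol; 15 C26 polyenyl iodide
Product: 17 (2R,5R,6R)-2,6-cyclolycopene-1,5-diol, via alkenylalane 16 (not isolated)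
Conditions: AlMe3 (4.5 equiv), Cp2ZrCl2 (0.3 equiv), ClCH2CH2Cl, 0 °C to 23 °C; evaporate volatiles; then 15, ZnCl2 (1 equiv), Pd2(dba)3 (2.5 mol %), P(2-furyl)3 (10 mol %), THF/DMF, 23 °C, dark; aq. NaHCO3/potassium sodium tartrate work-up; chromatography and crystallisation in the dark
Reagents that add atoms: trimethylaluminium, C[Al](C)C
Why: Trimethylaluminium first turns both tertiary hydroxyls into dimethylaluminium alkoxides (methane is lost), after which the methylzirconocene–alane pair adds methyl and metal syn across the terminal C9≡C10 triple bond, methyl to the internal C9 and aluminium to the terminal C10, to give (E)-alkenylalane 16. Zerovalent palladium inserts into the C11–I bond of 15, the alkenyl group passes from aluminium through zinc to palladium, and reductive elimination forms C10–C11 with retention on both partners. The closest known reaction type is the zirconium-catalysed methylalumination of conjugated terminal enynes followed by palladium/zinc-co-catalysed alkenyl–alkenyl (Negishi) coupling, as used for retinoid and carotenoid chains. No ring is closed and no stereocentre is created; what the step must deliver is regio- and syn-selective carbometalation and an all-E triene at C7–C12. The unsubstituted alkyne terminus of 9 secures the regiochemistry, the concerted syn addition fixes the 9E geometry, and stereoretentive transmetalation and coupling carry over the 11E geometry set in step 11. Because the medium is free of Brønsted acid, strong base and ylides, the allylic C6–H and the C1 and C5 carbinols, masked as aluminium alkoxides until work-up, are expected to survive.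

**Compound list**

1 | (R)-(+)-α-terpineol, 2-[(1R)-4-methylcyclohex-3-en-1-yl]propan-2-ol | CC1=CC[C@@H](CC1)C(C)(C)O | starting material
2 | (3R)-3-(2-hydroxypropan-2-yl)-6-oxoheptanal | CC(=O)CC[C@H](CC=O)C(C)(C)O | intermediate
3 | (5R)-5-(2-hydroxypropan-2-yl)-2-methylcyclopent-1-ene-1-carbaldehyde | O=CC1=C(C)CC[C@H]1C(C)(C)O | intermediate
4 | (1S,2S,5R)-2-(2-hydroxypropan-2-yl)-5-methyl-6-oxabicyclo[3.1.0]hexane-1-carbaldehyde | O=C[C@@]12O[C@]1(C)CC[C@H]2C(C)(C)O | intermediate
5 | (1R,2R,5R)-2-hydroxy-5-(2-hydroxypropan-2-yl)-2-methylcyclopentane-1-carbaldehyde | O=C[C@@H]1[C@H](C(C)(C)O)CC[C@@]1(C)O | intermediate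
6 | (1R,2S,3R)-3-(2-hydroxypropan-2-yl)-2-[(E)-2-iodoethenyl]-1-methylcyclopentan-1-ol | I/C=C/[C@@H]1[C@H](C(C)(C)O)CC[C@@]1(C)O | intermediate
7 | trimethylsilylacetylene | C#C[Si](C)(C)C | starting material
8 | (1R,2R,3R)-3-(2-hydroxypropan-2-yl)-1-methyl-2-[(E)-4-(trimethylsilyl)but-1-en-3-yn-1-yl]cyclopentan-1-ol | C[Si](C)(C)C#C/C=C/[C@@H]1[C@H](C(C)(C)O)CC[C@@]1(C)O | intermediate
9 | (1R,2R,3R)-2-[(E)-but-1-en-3-yn-1-yl]-3-(2-hydroxypropan-2-yl)-1-methylcyclopentan-1-ol (end-group enyne, C1–C10) | C#C/C=C/[C@@H]1[C@H](C(C)(C)O)CC[C@@]1(C)O | intermediate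
10 | (3E,5E)-pseudoionone, (3E,5E)-6,10-dimethylundeca-3,5,9-trien-2-one | CC(C)=CCC/C(C)=C/C=C/C(C)=O | starting material
11 | vinyl-ψ-ionol, (4E,6E)-3,7,11-trimethyldodeca-1,4,6,10-tetraen-3-ol (racemic) | CC(C)=CCC/C(C)=C/C=C/C(C)(O)C=C | intermediate
12 | [(2E,4E,6E)-3,7,11-trimethyldodeca-2,4,6,10-tetraen-1-yl]triphenylphosphonium bromide | CC(C)=CCC/C(C)=C/C=C/C(C)=C/C[P+](c1ccccc1)(c1ccccc1)c1ccccc1.[Br-] | intermediate
13 | (2E,4E,6E)-2,7-dimethylocta-2,4,6-trienedial | O=C/C(C)=C/C=C/C=C(C)/C=O | starting material
14 | (2E,4E,6E,8E,10E,12E,14E)-2,7,11,15,19-pentamethylicosa-2,4,6,8,10,12,14,18-octaenal | CC(C)=CCC/C(C)=C/C=C/C(C)=C/C=C/C(C)=C/C=C/C=C(C)/C=O | intermediate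
15 | (1E,3E,5E,7E,9E,11E,13E,15E)-1-iodo-3,8,12,16,20-pentamethylhenicosa-1,3,5,7,9,11,13,15,19-nonaene (C11–C1') | CC(C)=CCC/C(C)=C/C=C/C(C)=C/C=C/C(C)=C/C=C/C=C(C)/C=C/I | intermediate
16 | (1E,3E)-dienyl dimethylalane from 9, methyl on C9, aluminium on C10, both hydroxyls as dimethylaluminium alkoxides | C[Al](C)/C=C(C)/C=C/[C@@H]1[C@H](C(C)(C)O[Al](C)C)CC[C@@]1(C)O[Al](C)C | intermediate
17 | (2R,5R,6R)-2,6-cyclolycopene-1,5-diol | CC(C)=CCC/C(C)=C/C=C/C(C)=C/C=C/C(C)=C/C=C/C=C(C)/C=C/C=C(C)/C=C/[C@@H]1[C@H](C(C)(C)O)CC[C@@]1(C)O | target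

**Step count**

Total: 12 steps. Longest linear sequence: 8 steps (steps 1–7 and 12); the chain half takes 4 steps (8–11) before the junction.

**Steps most likely to fail**

Step 12. The carbometalation may be slow or regiochemically unclean in the presence of two aluminium alkoxides, methyl may transfer in place of the alkenyl group, or the heptaenyl iodide may decompose before it couples. The fallback sets out from 9 and 14 and comes back at 17. Enyne 9 is methylaluminated as in step 12 and the alane 16 is quenched with I2 to give (1R,2R,3R)-3-(2-hydroxypropan-2-yl)-2-[(1E,3E)-4-iodo-3-methylbuta-1,3-dien-1-yl]-1-methylcyclopentan-1-ol F1, which can be purified. Aldehyde 14 is converted by chromium-mediated stannylolefination (Bu3SnCHBr2, CrCl2, LiI, THF/DMF) into the (E)-polyenyl tributylstannane F2. Stille coupling of F1 with F2 (Pd2(dba)3, AsPh3, NMP, rt, dark) then gives 17. The same two bonds are made (C9–CH3 by methylalumination, C10–C11 by palladium-catalysed sp2–sp2 coupling), but carbometalation and coupling are separated and the polarity of the coupling is reversed, so iodide 15 is no longer needed.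

Step 4. The aldehyde may be reduced, the aldol may undergo retro-aldol cleavage or dehydration, or the enol may be protonated on the wrong face or epimerise at C6. The fallback sets out from 4 and comes back at 5. Wharton transposition (N2H4·H2O, cat. AcOH, MeOH, 0 °C to rt) gives (1R,3R)-3-(2-hydroxypropan-2-yl)-1-methyl-2-methylidenecyclopentan-1-ol F3. Hydroboration with 9-BBN from the face opposite the C2 arm and the C5 methyl, followed by NaOH/H2O2, gives (1R,2S,3R)-2-(hydroxymethyl)-3-(2-hydroxypropan-2-yl)-1-methylcyclopentan-1-ol F4. Dess–Martin oxidation of the only oxidisable (primary) alcohol, buffered with NaHCO3, returns 5. Here the C6 hydrogen is delivered by hydroboration of an exocyclic alkene instead of by enol protonation.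

Step 3. Facial selectivity may be poor, or alkaline peroxide may oxidise the formyl group. The fallback sets out from 3 and comes back at 4. Luche reduction (NaBH4, CeCl3·7H2O, MeOH, 0 °C) gives [(5R)-5-(2-hydroxypropan-2-yl)-2-methylcyclopent-1-en-1-yl]methanol F5. Sharpless asymmetric epoxidation (Ti(OiPr)4, D-(−)-diethyl tartrate, t-BuOOH, 4 Å molecular sieves, CH2Cl2, −20 °C) gives [(1R,2S,5R)-2-(2-hydroxypropan-2-yl)-5-methyl-6-oxabicyclo[3.1.0]hexan-1-yl]methanol F6; this tartrate delivers oxygen to the face opposite the arm, so reagent control reinforces the substrate bias. Dess–Martin oxidation (NaHCO3, CH2Cl2) returns 4.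

**Further compounds**

F1 | step 12 | (1R,2R,3R)-3-(2-hydroxypropan-2-yl)-2-[(1E,3E)-4-iodo-3-methylbuta-1,3-dien-1-yl]-1-methylcyclopentan-1-ol | I/C=C(C)/C=C/[C@@H]1[C@H](C(C)(C)O)CC[C@@]1(C)O
F2 | step 12 | tributyl[(1E,3E,5E,7E,9E,11E,13E,15E)-3,8,12,16,20-pentamethylhenicosa-1,3,5,7,9,11,13,15,19-nonaen-1-yl]stannane | CC(C)=CCC/C(C)=C/C=C/C(C)=C/C=C/C(C)=C/C=C/C=C(C)/C=C/[Sn](CCCC)(CCCC)CCCC
F3 | step 4 | (1R,3R)-3-(2-hydroxypropan-2-yl)-1-methyl-2-methylidenecyclopentan-1-ol | C=C1[C@H](C(C)(C)O)CC[C@@]1(C)O
F4 | step 4 | (1R,2S,3R)-2-(hydroxymethyl)-3-(2-hydroxypropan-2-yl)-1-methylcyclopentan-1-ol | OC[C@@H]1[C@H](C(C)(C)O)CC[C@@]1(C)O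
F5 | step 3 | [(5R)-5-(2-hydroxypropan-2-yl)-2-methylcyclopent-1-en-1-yl]methanol | OCC1=C(C)CC[C@H]1C(C)(C)O
F6 | step 3 | [(1R,2S,5R)-2-(2-hydroxypropan-2-yl)-5-methyl-6-oxabicyclo[3.1.0]hexan-1-yl]methanol | OC[C@@]12O[C@]1(C)CC[C@H]2C(C)(C)O
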